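**Retrosynthetic overview**
- Target 26 is cut at the side-chain carbinol (threo-selective reduction of aryloxy ketone 25) and at the ArO–C bond (SN2 of phenol 19 on lactate-derived tosylate 24); the phenol oxygen comes from an aryl chloride by Pd-catalysed hydroxylation.
- The strategy rests on the tetrahydrofuran ring O1–C2–C3–C4–C5: the aryl group on C2 (ring B) is cis to the methyl on C3 within a 2,3-cis-3,4-trans-4,5-cis array, the less stable placement. O1–C2 is therefore made by SN2 closure with inversion at a benzylic mesylate whose ring B is kept electron-poor as 4-chloro-3-methoxyphenyl.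
- Mesylate 16 comes from lactone 9 (C3–C5 stereotriad) by Weinreb opening, silylation, addition of aryllithium 13 and CBS reduction.
- Lactone 9 comes from veratraldehyde by (Z)-crotylboration, hydroboration, oxidative lactonisation and trans-methylation.
- Ring order: the γ-lactone (step 3, opened again in step 5), then the tetrahydrofuran (step 10); the three benzene rings are bought.

Key step: step 10

Remark: metal alkoxides, borate esters and chelated tetrahedral adducts that are only protonated or hydrolysed in the aqueous work-up are counted as the product of their step; species made as a discrete stage in the flask that then react further carry their own number.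

Step 1
Reactants: 1 veratraldehyde; 2 (Z)-crotylboronic acid pinacol ester
Product: 3 (1S,2R)-1-(3,4-dimethoxyphenyl)-2-methylbut-3-en-1-ol
Conditions: (S)-TRIP [(S)-3,3′-bis(2,4,6-triisopropylphenyl)-1,1′-binaphthyl-2,2′-diyl hydrogen phosphate] (5 mol%), 4 Å MS, toluene, −30 °C; aq. NaHCO3 work-up
Reagents that add atoms: none
Why: Chiral-phosphoric-acid-catalysed crotylboration through a closed chair (Zimmerman–Traxler) transition state, in which the (Z)-crotyl geometry sets the syn C1/C2 relationship and the (S)-acid, hydrogen-bonded to a boronate oxygen, is expected to select the si face of the aldehyde to give (1S,2R).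

Step 2
Reactants: 3 (1S,2R)-1-(3,4-dimethoxyphenyl)-2-methylbut-3-en-1-ol
Product: 5 (1S,2R)-1-(3,4-dimethoxyphenyl)-2-methylbutane-1,4-diol, via bis(9-borabicyclononyl) adduct 4 (not isolated)
Conditions: 9-BBN (2.5 equiv), THF, 0 °C → rt; then 3 M aq. NaOH, 30% H2O2, 0 °C → rt
Reagents that add atoms: hydrogen peroxide, OO
Why: Hydroboration–oxidation, in which the bulky dialkylborane adds anti-Markovnikov to the terminal alkene and the C–B bond is oxidised with retention, while the free hydroxyl only consumes one equivalent of borane and neither stereocentre is touched.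

Step 3
Reactants: 5 (1S,2R)-1-(3,4-dimethoxyphenyl)-2-methylbutane-1,4-diol
Product: 7 (4R,5S)-5-(3,4-dimethoxyphenyl)-4-methyldihydrofuran-2(3H)-one, via lactol 6 (not isolated)
Conditions: TEMPO (2,2,6,6-tetramethylpiperidin-1-oxyl, 20 mol%), PhI(OAc)2 (2.5 equiv), CH2Cl2, rt
Reagents that add atoms: none
Why: Oxidative lactonisation of a 1,4-diol, in which the oxoammonium oxidant takes the primary alcohol to the aldehyde faster than the secondary one, the aldehyde is trapped by the benzylic hydroxyl as lactol 6 and this is oxidised again to the lactone, with C4 and C5 unchanged.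

Step 4
Reactants: 7 (4R,5S)-5-(3,4-dimethoxyphenyl)-4-methyldihydrofuran-2(3H)-one
Product: 9 (3R,4R,5S)-5-(3,4-dimethoxyphenyl)-3,4-dimethyldihydrofuran-2(3H)-one, via lithium enolate 8 (not isolated)
Conditions: LiN(SiMe3)2 (1.1 equiv), THF, −78 °C; then MeI (3 equiv), −78 → −40 °C
Reagents that add atoms: iodomethane, CI
Why: Kinetic enolate alkylation, in which iodomethane approaches the lactone enolate on the face opposite the cis-disposed C4 methyl and C5 aryl groups and so sets (3R) with the new methyl trans to the C4 methyl.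

Step 5
Reactants: 9 (3R,4R,5S)-5-(3,4-dimethoxyphenyl)-3,4-dimethyldihydrofuran-2(3H)-one
Product: 10 (2R,3R,4S)-4-(3,4-dimethoxyphenyl)-4-hydroxy-N-methoxy-N,2,3-trimethylbutanamide
Conditions: MeNH(OMe)·HCl (3 equiv), AlMe3 (3 equiv), CH2Cl2, 0 °C → rt; aq. KNaC4H4O6 (potassium sodium tartrate) work-up at 0 °C; used at once
Reagents that add atoms: N,O-dimethylhydroxylamine hydrochloride, CNOC.Cl
Why: Aluminium-amide aminolysis of the lactone (Weinreb amide formation) cleaves only the acyl C–O bond, so the three stereocentres keep their configuration and the benzylic hydroxyl is set free for differentiation.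

Step 6
Reactants: 10 (2R,3R,4S)-4-(3,4-dimethoxyphenyl)-4-hydroxy-N-methoxy-N,2,3-trimethylbutanamide
Product: 11 (2R,3R,4S)-4-(tert-butyldimethylsilyloxy)-4-(3,4-dimethoxyphenyl)-N-methoxy-N,2,3-trimethylbutanamide
Conditions: TBSOTf (1.3 equiv), 2,6-lutidine (2.5 equiv), CH2Cl2, −78 → −40 °C
Reagents that add atoms: tert-butyldimethylsilyl trifluoromethanesulfonate, CC(C)(C)[Si](C)(C)OS(=O)(=O)C(F)(F)F
Why: O-Silylation with the silyl triflate is fast at low temperature and should outpace relactonisation, while 2,6-lutidine buffers the acid so that the electron-rich benzylic C–O bond does not ionise.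

Step 7
Reactants: 12 4-bromo-1-chloro-2-methoxybenzene; 11 (2R,3R,4S)-4-(tert-butyldimethylsilyloxy)-4-(3,4-dimethoxyphenyl)-N-methoxy-N,2,3-trimethylbutanamide
Product: 14 (2R,3R,4S)-4-(tert-butyldimethylsilyloxy)-1-(4-chloro-3-methoxyphenyl)-4-(3,4-dimethoxyphenyl)-2,3-dimethylbutan-1-one, via (4-chloro-3-methoxyphenyl)lithium 13 (not isolated)
Conditions: 12 (1.4 equiv), nBuLi (1.35 equiv), THF, −78 °C, 20 min; then 11, −78 → −30 °C; sat. aq. NH4Cl
Reagents that add atoms: none
Why: Weinreb ketone synthesis, in which bromine–lithium exchange is far faster than chlorine–lithium exchange at −78 °C and the aryllithium adds only once because the chelated tetrahedral adduct survives until the quench, leaving the α-stereocentre untouched.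

Step 8
Reactants: 14 (2R,3R,4S)-4-(tert-butyldimethylsilyloxy)-1-(4-chloro-3-methoxyphenyl)-4-(3,4-dimethoxyphenyl)-2,3-dimethylbutan-1-one
Product: 15 (1R,2R,3R,4S)-4-(tert-butyldimethylsilyloxy)-1-(4-chloro-3-methoxyphenyl)-4-(3,4-dimethoxyphenyl)-2,3-dimethylbutan-1-ol
Conditions: 2-methyl-CBS-oxazaborolidine [1-methyl-3,3-diphenyltetrahydro-1H,3H-pyrrolo[1,2-c][1,3,2]oxazaborole] (0.5 equiv; the enantiomer that gives the 1R alcohol), BH3·SMe2 (1.5 equiv), THF, −20 °C; MeOH quench
Reagents that add atoms: none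
Why: Corey–Bakshi–Shibata reduction, in which the chosen oxazaborolidine delivers hydride to the face that gives the (1R)-carbinol with the aryl group as the large substituent, and the Felkin–Anh preference of the α-methyl ketone (1,2-anti) points the same way, so reagent and substrate control are matched.

Step 9
Reactants: 15 (1R,2R,3R,4S)-4-(tert-butyldimethylsilyloxy)-1-(4-chloro-3-methoxyphenyl)-4-(3,4-dimethoxyphenyl)-2,3-dimethylbutan-1-ol
Product: 16 (1R,2R,3R,4S)-4-(tert-butyldimethylsilyloxy)-1-(4-chloro-3-methoxyphenyl)-4-(3,4-dimethoxyphenyl)-2,3-dimethylbutyl methanesulfonate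
Conditions: Ms2O (1.5 equiv), Et3N (3 equiv), DMAP (0.1 equiv), CH2Cl2, −20 → 0 °C; cold aq. NaHCO3 work-up, crude mesylate used at once
Reagents that add atoms: methanesulfonic anhydride, CS(=O)(=O)OS(C)(=O)=O
Why: O-Sulfonylation forms only the O–S bond and so keeps the (1R) configuration, the chloride-free anhydride avoids displacement to a benzylic chloride, and the electron-poor aryl ring keeps the benzylic mesylate from ionising.

Step 10
Reactants: 16 (1R,2R,3R,4S)-4-(tert-butyldimethylsilyloxy)-1-(4-chloro-3-methoxyphenyl)-4-(3,4-dimethoxyphenyl)-2,3-dimethylbutyl methanesulfonate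
Product: 18 (2S,3R,4R,5S)-2-(4-chloro-3-methoxyphenyl)-5-(3,4-dimethoxyphenyl)-3,4-dimethyltetrahydrofuran, via tetrabutylammonium alkoxide 17 (not isolated)
Conditions: Bu4NF (2 equiv, 1 M in THF), THF, 0 °C → rt
Reagents that add atoms: none
Why: Fluoride cleaves the O–Si bond of 16 and the tetrabutylammonium alkoxide 17 so formed attacks the benzylic carbon from the side opposite the mesylate, forming the O1–C2 bond in a single SN2 event; the closest known reaction type is the intramolecular Williamson etherification of a 1,4-diol monosulfonate. The tetrahydrofuran ring closes in the 5-exo-tet mode, helped by the two backbone methyl groups, which favour the folded conformer. The one new stereocentre, C2, is controlled by the (1R) configuration of the mesylate, which is inverted to (2S) and so places ring B cis to the C3 methyl, while C3, C4 and C5 are carried through unchanged. The step needs substitution with clean inversion to outrun ionisation to a benzylic cation and E2 loss of methanesulfonic acid. The para-chloro and meta-methoxy substituents of ring B, both electron-withdrawing toward the benzylic carbon, suppress the cation, and the intramolecular five-membered closure is expected to be much faster than attack of fluoride as a base or nucleophile.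

Step 11
Reactants: 18 (2S,3R,4R,5S)-2-(4-chloro-3-methoxyphenyl)-5-(3,4-dimethoxyphenyl)-3,4-dimethyltetrahydrofuran
Product: 19 4-[(2S,3R,4R,5S)-5-(3,4-dimethoxyphenyl)-3,4-dimethyltetrahydrofuran-2-yl]-2-methoxyphenol
Conditions: Pd2(dba)3 (2 mol%), tBuXPhos (2-di-tert-butylphosphino-2′,4′,6′-triisopropylbiphenyl, 8 mol%), KOH (4 equiv), 1,4-dioxane/H2O 1:1, 100 °C; then 1 M HCl to pH 5
Reagents that add atoms: potassium hydroxide, [K+].[OH-]
Why: Palladium-catalysed C–O coupling of an aryl chloride with hydroxide (oxidative addition to the zerovalent palladium–biarylphosphine complex, chloride/hydroxide exchange, C–O reductive elimination promoted by the bulky ligand), under which the non-acidic tetrahydrofuran stereocentres should stay unchanged.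

Step 12
Reactants: 20 ethyl (S)-lactate
Product: 21 (S)-2-hydroxy-N-methoxy-N-methylpropanamide
Conditions: MeNH(OMe)·HCl (2.5 equiv), iPrMgCl (5 equiv), THF, −20 → 0 °C; sat. aq. NH4Cl
Reagents that add atoms: N,O-dimethylhydroxylamine hydrochloride, CNOC.Cl
Why: Magnesium-amide aminolysis of the ester (Weinreb amide formation) takes place at the acyl carbon only, with the α-hydroxyl held as its magnesium alkoxide, so the (S)-centre is retained.

Step 13
Reactants: 21 (S)-2-hydroxy-N-methoxy-N-methylpropanamide; 22 3,4-dimethoxyphenylmagnesium bromide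
Product: 23 (S)-1-(3,4-dimethoxyphenyl)-2-hydroxypropan-1-one
Conditions: 22 (3 equiv), THF, 0 °C → rt; sat. aq. NH4Cl
Reagents that add atoms: none
Why: Grignard addition to a Weinreb amide, in which the first equivalent deprotonates the hydroxyl and the next adds once to give a chelated tetrahedral adduct that collapses to the ketone only on work-up, the α-alkoxide shielding the stereocentre from enolisation.

Step 14
Reactants: 23 (S)-1-(3,4-dimethoxyphenyl)-2-hydroxypropan-1-one
Product: 24 (S)-1-(3,4-dimethoxyphenyl)-1-oxopropan-2-yl 4-methylbenzenesulfonate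
Conditions: TsCl (1.3 equiv), pyridine (3 equiv), DMAP (0.1 equiv), CH2Cl2, 0 °C
Reagents that add atoms: p-toluenesulfonyl chloride, Cc1ccc(cc1)S(Cl)(=O)=O
Why: O-Sulfonylation of the secondary alcohol does not break the C–O bond and so gives the (S)-α-tosyloxy ketone with retention, as an SN2-activated electrophile.

Step 15
Reactants: 19 4-[(2S,3R,4R,5S)-5-(3,4-dimethoxyphenyl)-3,4-dimethyltetrahydrofuran-2-yl]-2-methoxyphenol; 24 (S)-1-(3,4-dimethoxyphenyl)-1-oxopropan-2-yl 4-methylbenzenesulfonate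
Product: 25 (R)-1-(3,4-dimethoxyphenyl)-2-{4-[(2S,3R,4R,5S)-5-(3,4-dimethoxyphenyl)-3,4-dimethyltetrahydrofuran-2-yl]-2-methoxyphenoxy}propan-1-one
Conditions: BEMP (2-tert-butylimino-2-diethylamino-1,3-dimethylperhydro-1,3,2-diazaphosphorine, 1.1 equiv), CH2Cl2, 0 °C → rt
Reagents that add atoms: none
Why: Williamson-type SN2 displacement of the α-keto tosylate by the phenoxide proceeds with inversion to the (R)-α-aryloxy ketone, the carbonyl group accelerating substitution so that it should outrun enolisation when only one equivalent of the non-nucleophilic phosphazene base is present.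

Step 16
Reactants: 25 (R)-1-(3,4-dimethoxyphenyl)-2-{4-[(2S,3R,4R,5S)-5-(3,4-dimethoxyphenyl)-3,4-dimethyltetrahydrofuran-2-yl]-2-methoxyphenoxy}propan-1-one
Product: 26 (1R,2R)-1-(3,4-dimethoxyphenyl)-2-{4-[(2S,3R,4R,5S)-5-(3,4-dimethoxyphenyl)-3,4-dimethyltetrahydrofuran-2-yl]-2-methoxyphenoxy}propan-1-ol
Conditions: borohydride-form anion-exchange resin (polystyrene–CH2NMe3+ BH4−, about 3 equiv of hydride), MeOH, 0 °C
Reagents that add atoms: none
Why: Hydride addition under non-chelating conditions (quaternary ammonium counter-ion, protic solvent) follows the polar Felkin–Anh model with the aryloxy C–O bond anti to the incoming hydride, which sets (1R) and should give the threo (1R,2R) alcohol.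

**Compound list**
1 | veratraldehyde (3,4-dimethoxybenzaldehyde) | COc1ccc(C=O)cc1OC | starting material
2 | (Z)-crotylboronic acid pinacol ester, 2-[(2Z)-but-2-en-1-yl]-4,4,5,5-tetramethyl-1,3,2-dioxaborolane | C/C=C\CB1OC(C)(C)C(C)(C)O1 | starting material
3 | (1S,2R)-1-(3,4-dimethoxyphenyl)-2-methylbut-3-en-1-ol | C=C[C@@H](C)[C@H](O)c1ccc(OC)c(OC)c1 | intermediate
4 | 9-[(3R,4S)-4-(9-borabicyclo[3.3.1]nonan-9-yloxy)-4-(3,4-dimethoxyphenyl)-3-methylbutyl]-9-borabicyclo[3.3.1]nonane | COc1ccc(cc1OC)[C@@H](OB1C2CCCC1CCC2)[C@H](C)CCB1C2CCCC1CCC2 | intermediate (not isolated)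
5 | (1S,2R)-1-(3,4-dimethoxyphenyl)-2-methylbutane-1,4-diol | OCC[C@@H](C)[C@H](O)c1ccc(OC)c(OC)c1 | intermediate
6 | (4R,5S)-5-(3,4-dimethoxyphenyl)-4-methyltetrahydrofuran-2-ol (lactol, both anomers) | OC1C[C@@H](C)[C@@H](c2ccc(OC)c(OC)c2)O1 | intermediate (not isolated)
7 | (4R,5S)-5-(3,4-dimethoxyphenyl)-4-methyldihydrofuran-2(3H)-one | O=C1C[C@@H](C)[C@@H](c2ccc(OC)c(OC)c2)O1 | intermediate
8 | lithium enolate of 7, lithium (4R,5S)-5-(3,4-dimethoxyphenyl)-4-methyl-4,5-dihydrofuran-2-olate | [Li]OC1=C[C@@H](C)[C@@H](c2ccc(OC)c(OC)c2)O1 | intermediate (not isolated)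
9 | (3R,4R,5S)-5-(3,4-dimethoxyphenyl)-3,4-dimethyldihydrofuran-2(3H)-one | O=C1[C@H](C)[C@@H](C)[C@@H](c2ccc(OC)c(OC)c2)O1 | intermediate
10 | (2R,3R,4S)-4-(3,4-dimethoxyphenyl)-4-hydroxy-N-methoxy-N,2,3-trimethylbutanamide | CON(C)C(=O)[C@H](C)[C@@H](C)[C@H](O)c1ccc(OC)c(OC)c1 | intermediate
11 | (2R,3R,4S)-4-(tert-butyldimethylsilyloxy)-4-(3,4-dimethoxyphenyl)-N-methoxy-N,2,3-trimethylbutanamide | CON(C)C(=O)[C@H](C)[C@@H](C)[C@H](O[Si](C)(C)C(C)(C)C)c1ccc(OC)c(OC)c1 | intermediate
12 | 4-bromo-1-chloro-2-methoxybenzene | COc1cc(Br)ccc1Cl | starting material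
13 | (4-chloro-3-methoxyphenyl)lithium | COc1cc([Li])ccc1Cl | intermediate (not isolated)
14 | (2R,3R,4S)-4-(tert-butyldimethylsilyloxy)-1-(4-chloro-3-methoxyphenyl)-4-(3,4-dimethoxyphenyl)-2,3-dimethylbutan-1-one | COc1cc(ccc1Cl)C(=O)[C@H](C)[C@@H](C)[C@H](O[Si](C)(C)C(C)(C)C)c1ccc(OC)c(OC)c1 | intermediate
15 | (1R,2R,3R,4S)-4-(tert-butyldimethylsilyloxy)-1-(4-chloro-3-methoxyphenyl)-4-(3,4-dimethoxyphenyl)-2,3-dimethylbutan-1-ol | COc1cc(ccc1Cl)[C@H](O)[C@H](C)[C@@H](C)[C@H](O[Si](C)(C)C(C)(C)C)c1ccc(OC)c(OC)c1 | intermediate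
16 | (1R,2R,3R,4S)-4-(tert-butyldimethylsilyloxy)-1-(4-chloro-3-methoxyphenyl)-4-(3,4-dimethoxyphenyl)-2,3-dimethylbutyl methanesulfonate | COc1cc(ccc1Cl)[C@H](OS(C)(=O)=O)[C@H](C)[C@@H](C)[C@H](O[Si](C)(C)C(C)(C)C)c1ccc(OC)c(OC)c1 | intermediate
17 | tetrabutylammonium (1S,2R,3R,4R)-4-(4-chloro-3-methoxyphenyl)-1-(3,4-dimethoxyphenyl)-4-(methanesulfonyloxy)-2,3-dimethylbutan-1-olate | COc1cc(ccc1Cl)[C@H](OS(C)(=O)=O)[C@H](C)[C@@H](C)[C@H]([O-])c1ccc(OC)c(OC)c1.CCCC[N+](CCCC)(CCCC)CCCC | intermediate (not isolated)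
18 | (2S,3R,4R,5S)-2-(4-chloro-3-methoxyphenyl)-5-(3,4-dimethoxyphenyl)-3,4-dimethyltetrahydrofuran | COc1cc(ccc1Cl)[C@H]1O[C@H](c2ccc(OC)c(OC)c2)[C@H](C)[C@H]1C | intermediate
19 | 4-[(2S,3R,4R,5S)-5-(3,4-dimethoxyphenyl)-3,4-dimethyltetrahydrofuran-2-yl]-2-methoxyphenol | COc1cc(ccc1O)[C@H]1O[C@H](c2ccc(OC)c(OC)c2)[C@H](C)[C@H]1C | intermediate
20 | ethyl (S)-lactate | CCOC(=O)[C@H](C)O | starting material
21 | (S)-2-hydroxy-N-methoxy-N-methylpropanamide | CON(C)C(=O)[C@H](C)O | intermediate
22 | 3,4-dimethoxyphenylmagnesium bromide (commercial solution in THF) | COc1ccc([Mg]Br)cc1OC | starting material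
23 | (S)-1-(3,4-dimethoxyphenyl)-2-hydroxypropan-1-one | COc1ccc(C(=O)[C@H](C)O)cc1OC | intermediate
24 | (S)-1-(3,4-dimethoxyphenyl)-1-oxopropan-2-yl 4-methylbenzenesulfonate | COc1ccc(C(=O)[C@H](C)OS(=O)(=O)c2ccc(C)cc2)cc1OC | intermediate
25 | (R)-1-(3,4-dimethoxyphenyl)-2-{4-[(2S,3R,4R,5S)-5-(3,4-dimethoxyphenyl)-3,4-dimethyltetrahydrofuran-2-yl]-2-methoxyphenoxy}propan-1-one | COc1ccc(C(=O)[C@@H](C)Oc2ccc([C@H]3O[C@H](c4ccc(OC)c(OC)c4)[C@H](C)[C@H]3C)cc2OC)cc1OC | intermediate
26 | (1R,2R)-1-(3,4-dimethoxyphenyl)-2-{4-[(2S,3R,4R,5S)-5-(3,4-dimethoxyphenyl)-3,4-dimethyltetrahydrofuran-2-yl]-2-methoxyphenoxy}propan-1-ol | COc1ccc([C@@H](O)[C@@H](C)Oc2ccc([C@H]3O[C@H](c4ccc(OC)c(OC)c4)[C@H](C)[C@H]3C)cc2OC)cc1OC | target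

**Step count**
Total step count: 16. Longest linear sequence: 13 steps (steps 1–11, 15 and 16, from veratraldehyde); steps 12–14 make the side-chain electrophile 24.

**Steps most likely to fail**

Step 10 (ring closure). If desilylation is slow, fluoride can act on the benzylic mesylate as a base or nucleophile (E2 loss of methanesulfonic acid, substitution, or partial ionisation), so that material is lost or the C2 configuration is eroded.
- Fallback: sets out from lactone 9 and makes the C2–aryl bond on a preformed ring instead of the O1–C2 bond.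
- Reduction of 9 with iBu2AlH (CH2Cl2, −78 °C) should give the lactol (3R,4R,5S)-5-(3,4-dimethoxyphenyl)-3,4-dimethyltetrahydrofuran-2-ol F1.
- Benzenesulfinic acid and CaCl2 (CH2Cl2, rt) should convert it into (3R,4R,5S)-2-(benzenesulfonyl)-5-(3,4-dimethoxyphenyl)-3,4-dimethyltetrahydrofuran F2.
- Aryllithium 13 is transmetallated with ZnBr2 to (4-chloro-3-methoxyphenyl)zinc bromide F3, which is added to F2 in THF at rt.
- Arylzinc addition to the oxocarbenium ion released from such 2-sulfonyl ethers is expected to place the aryl group cis to the C3 methyl, and the sequence comes back to the route at 18.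

Step 15 (phenol alkylation). Base-induced enolisation of tosylate 24 or of ketone 25 would erode the configuration at the carbon bearing the aryloxy group before or after substitution.
- Fallback: sets out from phenol 19 and ethyl (S)-lactate 20 and forms the ether bond at the ester oxidation level, where the α-proton is far less acidic.
- Mitsunobu etherification (PPh3, diisopropyl azodicarboxylate, THF, 0 °C) with inversion should give ethyl (R)-2-{4-[(2S,3R,4R,5S)-5-(3,4-dimethoxyphenyl)-3,4-dimethyltetrahydrofuran-2-yl]-2-methoxyphenoxy}propanoate F4.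
- MeNH(OMe)·HCl and iPrMgCl (THF, −20 °C) should give (R)-2-{4-[(2S,3R,4R,5S)-5-(3,4-dimethoxyphenyl)-3,4-dimethyltetrahydrofuran-2-yl]-2-methoxyphenoxy}-N-methoxy-N-methylpropanamide F5.
- Addition of Grignard reagent 22 to F5 comes back to the route at 25.

Step 16 (final reduction). Poor facial selectivity in the hydride addition (a chelation-type pathway competing with the Felkin–Anh one) would leave the carbinol centre as a mixture.
- Fallback: sets out from ketone 25 and reaches the threo alcohol by deliberate erythro reduction followed by inversion.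
- Chelation-controlled reduction with Zn(BH4)2 (Et2O, −20 °C) should give the erythro alcohol (1S,2R)-1-(3,4-dimethoxyphenyl)-2-{4-[(2S,3R,4R,5S)-5-(3,4-dimethoxyphenyl)-3,4-dimethyltetrahydrofuran-2-yl]-2-methoxyphenoxy}propan-1-ol F6.
- Mitsunobu inversion with 4-nitrobenzoic acid (PPh3, diisopropyl azodicarboxylate, THF) should give (1R,2R)-1-(3,4-dimethoxyphenyl)-2-{4-[(2S,3R,4R,5S)-5-(3,4-dimethoxyphenyl)-3,4-dimethyltetrahydrofuran-2-yl]-2-methoxyphenoxy}propyl 4-nitrobenzoate F7.
- Methanolysis of F7 (K2CO3, MeOH) comes back to the route at 26.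

Further compounds
F1 | step 10 | (3R,4R,5S)-5-(3,4-dimethoxyphenyl)-3,4-dimethyltetrahydrofuran-2-ol | OC1[C@H](C)[C@@H](C)[C@@H](c2ccc(OC)c(OC)c2)O1
F2 | step 10 | (3R,4R,5S)-2-(benzenesulfonyl)-5-(3,4-dimethoxyphenyl)-3,4-dimethyltetrahydrofuran | O=S(=O)(c1ccccc1)C1[C@H](C)[C@@H](C)[C@@H](c2ccc(OC)c(OC)c2)O1
F3 | step 10 | (4-chloro-3-methoxyphenyl)zinc bromide | COc1cc([Zn]Br)ccc1Cl
F4 | step 15 | ethyl (R)-2-{4-[(2S,3R,4R,5S)-5-(3,4-dimethoxyphenyl)-3,4-dimethyltetrahydrofuran-2-yl]-2-methoxyphenoxy}propanoate | CCOC(=O)[C@@H](C)Oc1ccc(cc1OC)[C@H]1O[C@H](c2ccc(OC)c(OC)c2)[C@H](C)[C@H]1C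
F5 | step 15 | (R)-2-{4-[(2S,3R,4R,5S)-5-(3,4-dimethoxyphenyl)-3,4-dimethyltetrahydrofuran-2-yl]-2-methoxyphenoxy}-N-methoxy-N-methylpropanamide | CON(C)C(=O)[C@@H](C)Oc1ccc(cc1OC)[C@H]1O[C@H](c2ccc(OC)c(OC)c2)[C@H](C)[C@H]1C
F6 | step 16 | (1S,2R)-1-(3,4-dimethoxyphenyl)-2-{4-[(2S,3R,4R,5S)-5-(3,4-dimethoxyphenyl)-3,4-dimethyltetrahydrofuran-2-yl]-2-methoxyphenoxy}propan-1-ol | COc1ccc([C@H](O)[C@@H](C)Oc2ccc([C@H]3O[C@H](c4ccc(OC)c(OC)c4)[C@H](C)[C@H]3C)cc2OC)cc1OC
F7 | step 16 | (1R,2R)-1-(3,4-dimethoxyphenyl)-2-{4-[(2S,3R,4R,5S)-5-(3,4-dimethoxyphenyl)-3,4-dimethyltetrahydrofuran-2-yl]-2-methoxyphenoxy}propyl 4-nitrobenzoate | COc1ccc([C@@H](OC(=O)c5ccc(cc5)[N+](=O)[O-])[C@@H](C)Oc2ccc([C@H]3O[C@H](c4ccc(OC)c(OC)c4)[C@H](C)[C@H]3C)cc2OC)cc1OC
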